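**Plan**
- Retrosynthesis: the C12–C13 bond of ring C (C8–C9–C11–C12–C13–C14) is cut and C12 is re-attached to C16, giving an isomeric bicyclo[3.2.1]octane with a seven-membered ring C8–C9–C11–C12–C16–C13–C14, a C16 methyl and an exo leaving group on C13. The C1–O and C2–O bonds go back to a Δ1 alkene, and C13–H to a C13 ketone.
- Enabling feature: C16 is next to bridgehead C13 and carries C17, so it can hold a tertiary cation, and the bridge carbon C12 can move between C13 and C16 on one face of the bicycle. The 13-hydroxy-16-ene unit of gibberellic acid gives exactly this isomeric ketone, so gibberellic acid is the chiral-pool source.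
- Order of events: rings A and B, the lactone and the five-membered ring C8–C14–C13–C16–C15 stay intact. Ring C is expanded to the seven-membered isomer in step 2 (this removes the 13-OH and hides the 16-methylene during osmylation) and is re-formed by contraction in step 6.
- Stereochemistry: C3, C4, C5, C6, C8, C9 and C10 come from gibberellic acid. C1 and C2 come from hydroxyl-directed syn-osmylation on the β face. C13 is set by inversion at the migration terminus, which the bridged frame enforces.

Key step: step 6

Assumption: gibberellic acid, the bulk fermentation product, is taken as a commercially available starting material, so this is a synthesis from the chiral pool.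

Here "exo" on C13 means the side of the one-carbon bridge C15; "endo" means the side of the three-carbon bridge C9–C11–C12.

**Step 1**
Reactants: 1 gibberellic acid
Product: 2 gibberellic acid 2-(trimethylsilyl)ethyl ester
Conditions: Me3SiCH2CH2OH (5 equiv), DCC, DMAP (cat.), THF–CH2Cl2, 0 °C → rt
Reagents that add atoms: 2-(trimethylsilyl)ethanol, C[Si](C)(C)CCO
Why: Steglich esterification of the C7 acid, giving an ester that is inert to the later oxidation, acylation and triflation steps and is cleaved at the end by fluoride without hydrolysis.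

**Step 2**
Reactants: 2 gibberellic acid 2-(trimethylsilyl)ethyl ester
Product: 3 abeo-ketone ester (C12 moved from C13 to C16; C17 now a methyl on quaternary C16; C13 a ketone; Δ1, 3β-OH and lactone unchanged)
Conditions: Co(salen) (salen = N,N′-bis(3,5-di-tert-butylsalicylidene)-1,2-cyclohexanediaminate, divalent cobalt, 5 mol %), N-fluoro-2,4,6-trimethylpyridinium triflate (1.5 equiv), PhSiH3 (1.5 equiv), PhCF3, 0 °C → rt; aq. NaHCO3
Reagents that add atoms: none
Why: Hydrogen-atom transfer from the cobalt hydride to the 1,1-disubstituted C16=C17 alkene (the 1,2-disubstituted Δ1 alkene would give only a secondary radical and should react far more slowly) gives the tertiary C16 radical, which is oxidised to the cation and undergoes semipinacol 1,2-shift of C12 from the carbinol carbon C13 (radical–polar crossover semipinacol rearrangement); C14 should not migrate because that would build a cyclobutane, and the configuration of C16 is fixed by the bridged frame.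

**Step 3**
Reactants: 3 abeo-ketone ester
Product: 5 1β,2β,3β-trihydroxy abeo-ketone ester, via osmium glycolate TMEDA complex 4 (not isolated)
Conditions: OsO4 (1.05 equiv), TMEDA (1.1 equiv), CH2Cl2, −78 °C; then conc. HCl, MeOH, rt
Reagents that add atoms: osmium tetroxide, O=[Os](=O)(=O)=O
Why: Hydroxyl-directed syn-dihydroxylation: the 3β-OH hydrogen-bonds to the OsO4·TMEDA reagent and delivers it to the β face of C1=C2, which is also the open face because the 19,10-lactone bridge covers the α face, so C1 and C2 are set cis to the 3β-OH.

**Step 4**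
Reactants: 5 1β,2β,3β-trihydroxy abeo-ketone ester
Product: 6 1β,2β,3β-triacetoxy abeo-ketone ester
Conditions: Ac2O, DMAP, pyridine, rt → 40 °C
Reagents that add atoms: acetic anhydride, CC(=O)OC(C)=O
Why: DMAP-catalysed acetylation of all three secondary hydroxyls, so that no free OH competes with C13–OH in the triflation and the 3-O-acyl group blocks retro-aldol opening of C3–C4.

**Step 5**
Reactants: 6 1β,2β,3β-triacetoxy abeo-ketone ester
Product: 7 exo-13-hydroxy triacetate ester
Conditions: [(η5-Ph4C4CO)2H]Ru2(CO)4(μ-H) (3 mol %), i-PrOH–toluene 1:1, 90 °C, until the epimer ratio no longer changes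
Reagents that add atoms: none
Why: Reversible ruthenium-catalysed transfer hydrogenation (Meerwein–Ponndorf–Verley type, neutral, esters untouched) lets the C13 epimers interconvert through the ketone, so the more stable exo alcohol should accumulate, since the endo OH is pressed against the axial hydrogen on C11; a kinetic hydride would attack the exo face and give the endo epimer.

**Step 6**
Reactants: 7 exo-13-hydroxy triacetate ester
Product: 9 target triacetate 2-(trimethylsilyl)ethyl ester, via exo-13-triflate 8 (not isolated)
Conditions: Tf2O (1.3 equiv), 2,6-di-tert-butyl-4-methylpyridine (3 equiv), CH2Cl2, −78 °C → 0 °C; aq. NaHCO3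
Reagents that add atoms: none
Why: The exo-triflate 8 should ionise with participation of the C16–C12 σ-bond antiperiplanar to C13–O, so C12 moves from C16 to C13, the charge passes to C16 as a tertiary cation, and the hindered pyridine takes a proton from C17 (Wagner–Meerwein 1,2-alkyl shift ended by loss of a proton). The closest known reaction type is the solvolytic rearrangement of exo-beyeran-16-yl sulfonates to kaur-16-enes (and of isobornyl derivatives to camphene), the laboratory counterpart of the beyeranyl-to-kauranyl shift of ent-kaurene biosynthesis. Ring C (C8–C9–C11–C12–C13–C14) is closed by this suprafacial 1,2-shift as a ring contraction: the seven-membered ring C8–C9–C11–C12–C16–C13–C14 loses C16 from its perimeter, while the five-membered ring C8–C14–C13–C16–C15 is kept and becomes ring D. The one new stereocentre, C13, forms with inversion because C12 enters on the endo face opposite the departing triflate, which is the only configuration the bridged frame can hold and leaves the 13-H of the target. The step needs C12 to migrate and not C15 or the methyl, which the exo configuration secures (only C16–C12 is aligned, and a C15 shift would build a cyclobutane); it also needs proton loss from C17 and not C15, which the three exposed methyl hydrogens should favour over a C15 methylene flanked by the 6β-ester.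

**Step 7**
Reactants: 9 target triacetate 2-(trimethylsilyl)ethyl ester
Product: 10 target 1,2,3-triacetate (free 7-acid)
Conditions: Bu4NF (3 equiv), THF, 0 °C → rt; then 1 M HCl to pH 3
Reagents that add atoms: none
Why: Fluoride attacks silicon and the ester fragments to the carboxylate, ethene and Me3SiF (β-elimination), which should leave the acetates, the lactone and the 16-methylene untouched while the 3-acetate still blocks retro-aldol.

**Step 8**
Reactants: 10 target 1,2,3-triacetate (free 7-acid)
Product: 11 target gibberellin (1β,2β,3β-trihydroxy-16-methylene 19,10-lactone 7-acid with 13-H)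
Conditions: K2CO3 (4 equiv), MeOH, 0 °C → rt, short reaction time; then 1 M HCl to pH 3, EtOAc extraction
Reagents that add atoms: none
Why: Mild base-catalysed methanolysis (Zemplén-type transesterification) should remove the three acetates without opening the hindered lactone, and is kept cold and brief to avoid retro-aldol epimerisation at C3.

**Compound list**
1 | gibberellic acid (3β,13-dihydroxy-1,16-diene 19,10-lactone 7-acid) | C=C1C[C@]23C[C@@]1(O)CC[C@H]2[C@@]12OC(=O)[C@@](C)([C@H]1[C@@H]3C(=O)O)[C@@H](O)C=C2 | starting material
2 | gibberellic acid 2-(trimethylsilyl)ethyl ester | C=C1C[C@]23C[C@@]1(O)CC[C@H]2[C@@]12OC(=O)[C@@](C)([C@H]1[C@@H]3C(=O)OCC[Si](C)(C)C)[C@@H](O)C=C2 | intermediate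
3 | abeo-ketone ester (C12 on C16, 16-methyl, 13-oxo, Δ1, 3β-OH) | C[C@@]12CC[C@H]3[C@@]45OC(=O)[C@@](C)([C@H]4[C@@H]([C@@]3(C2)CC1=O)C(=O)OCC[Si](C)(C)C)[C@@H](O)C=C5 | intermediate
4 | osmium glycolate TMEDA complex (hexavalent osmium; OsO2 bound to the oxygens on C1 and C2 and to both nitrogens of Me2NCH2CH2NMe2) | C[C@@]12CC[C@H]3[C@@]45OC(=O)[C@@](C)([C@H]4[C@@H]([C@@]3(C2)CC1=O)C(=O)OCC[Si](C)(C)C)[C@@H](O)[C@H]6O[Os-2]7(=O)(=O)(O[C@@H]56)[N+](C)(C)CC[N+]7(C)C | intermediate
5 | 1β,2β,3β-trihydroxy abeo-ketone ester | C[C@@]12CC[C@H]3[C@@]45OC(=O)[C@@](C)([C@H]4[C@@H]([C@@]3(C2)CC1=O)C(=O)OCC[Si](C)(C)C)[C@@H](O)[C@@H](O)[C@H]5O | intermediate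
6 | 1β,2β,3β-triacetoxy abeo-ketone ester | C[C@@]12CC[C@H]3[C@@]45OC(=O)[C@@](C)([C@H]4[C@@H]([C@@]3(C2)CC1=O)C(=O)OCC[Si](C)(C)C)[C@@H](OC(C)=O)[C@@H](OC(C)=O)[C@H]5OC(C)=O | intermediate
7 | exo-13-hydroxy triacetate ester (13-OH on the side of the C15 bridge) | C[C@@]12CC[C@H]3[C@@]45OC(=O)[C@@](C)([C@H]4[C@@H]([C@@]3(C2)C[C@@H]1O)C(=O)OCC[Si](C)(C)C)[C@@H](OC(C)=O)[C@@H](OC(C)=O)[C@H]5OC(C)=O | intermediate
8 | exo-13-triflate | C[C@@]12CC[C@H]3[C@@]45OC(=O)[C@@](C)([C@H]4[C@@H]([C@@]3(C2)C[C@@H]1OS(=O)(=O)C(F)(F)F)C(=O)OCC[Si](C)(C)C)[C@@H](OC(C)=O)[C@@H](OC(C)=O)[C@H]5OC(C)=O | intermediate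
9 | target triacetate 2-(trimethylsilyl)ethyl ester (1β,2β,3β-triacetoxy, 13-H, 16-methylene, 19,10-lactone) | C=C1C[C@]23C[C@H]1CC[C@H]2[C@@]12OC(=O)[C@@](C)([C@H]1[C@@H]3C(=O)OCC[Si](C)(C)C)[C@@H](OC(C)=O)[C@@H](OC(C)=O)[C@H]2OC(C)=O | intermediate
10 | target 1,2,3-triacetate (free 7-acid) | C=C1C[C@]23C[C@H]1CC[C@H]2[C@@]12OC(=O)[C@@](C)([C@H]1[C@@H]3C(=O)O)[C@@H](OC(C)=O)[C@@H](OC(C)=O)[C@H]2OC(C)=O | intermediate
11 | target gibberellin (1β,2β,3β-trihydroxy-16-methylene 19,10-lactone 7-acid with 13-H) | C=C1C[C@]23C[C@H]1CC[C@H]2[C@@]12OC(=O)[C@@](C)([C@H]1[C@@H]3C(=O)O)[C@@H](O)[C@@H](O)[C@H]2O | target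

**Totals**
Total step count: 8. Longest linear sequence: 8 steps (1 → 11).

**Steps most likely to fail**

Step 6. The C16 cation may lose its proton from C15 instead of C17, giving the endocyclic alkene, and some ion may leak away by transannular hydride shift from C12 to C13. The fallback sets out from 7 and returns at 9. The same ionisation is run and the endocyclic Δ15 alkene isomer F1 is collected as well. F1 is then moved to the exocyclic position by photochemical contra-thermodynamic positional isomerisation: (Bu4N)4W10O32 abstracts an allylic hydrogen from the C17 methyl under near-UV light, the allyl radical is trapped by Co(dmgH)2(py)Cl (trivalent cobalt) as an allylcobalt species, and this is protonated at C15. This gives 9.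

Step 5. Hydrogen transfer at the neopentyl ketone may be slow, or the equilibrium may not favour the exo alcohol enough. The fallback sets out from 6 and returns at 9 without passing through 7. Kinetic reduction with NaBH4 (THF–MeOH, −20 °C) delivers hydride to the exo face and should give the endo-13-hydroxy triacetate ester F2. Tf2O with 2,6-di-tert-butyl-4-methylpyridine converts it to the endo-13-triflate F3. F3 has no antiperiplanar C–C bond, so it is ionised without assistance in (CF3)2CHOH at rt over solid NaHCO3. The secondary C13 cation should then collapse by the same C12 shift to the C16 cation and on to 9.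

Step 2. The cobalt hydride may fail to discriminate between the two alkenes, or the C16 radical may be reduced or trapped before it is oxidised to the cation. The fallback sets out from 2 and returns at 3. PhSeCl with solid NaHCO3 (CH2Cl2, −78 °C) adds to the electron-rich C16=C17 alkene, and the seleniranium ion triggers the same semipinacol shift of C12. This gives the 17-phenylselanyl abeo-ketone ester F4. Bu3SnH with AIBN in benzene at 80 °C then cleaves the C–Se bond to give 3; the stannane is kept concentrated so that hydrogen transfer outruns a 1,2-acyl shift of the primary radical.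

**Further compounds**
F1 | step 6 | endocyclic Δ15 alkene isomer of 9 with a 16-methyl | CC1=C[C@]23C[C@H]1CC[C@H]2[C@@]12OC(=O)[C@@](C)([C@H]1[C@@H]3C(=O)OCC[Si](C)(C)C)[C@@H](OC(C)=O)[C@@H](OC(C)=O)[C@H]2OC(C)=O
F2 | step 5 | endo-13-hydroxy triacetate ester (C13 epimer of 7) | C[C@@]12CC[C@H]3[C@@]45OC(=O)[C@@](C)([C@H]4[C@@H]([C@@]3(C2)C[C@H]1O)C(=O)OCC[Si](C)(C)C)[C@@H](OC(C)=O)[C@@H](OC(C)=O)[C@H]5OC(C)=O
F3 | step 5 | endo-13-triflate (C13 epimer of 8) | C[C@@]12CC[C@H]3[C@@]45OC(=O)[C@@](C)([C@H]4[C@@H]([C@@]3(C2)C[C@H]1OS(=O)(=O)C(F)(F)F)C(=O)OCC[Si](C)(C)C)[C@@H](OC(C)=O)[C@@H](OC(C)=O)[C@H]5OC(C)=O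
F4 | step 2 | 17-phenylselanyl abeo-ketone ester | c1ccc(cc1)[Se]C[C@@]12CC[C@H]3[C@@]45OC(=O)[C@@](C)([C@H]4[C@@H]([C@@]3(C2)CC1=O)C(=O)OCC[Si](C)(C)C)[C@@H](O)C=C5
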